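**Retrosynthetic overview**

1. The target is a (2S)-flavanone: ring C (the dihydropyranone) carries ring B (3-hydroxy-4,5-dimethoxyphenyl) on C2 and is fused to ring A (7,8-dimethoxy).
2. The strategy rests on the C3–C4 bond of ring C, which joins the C3 methylene to the aryl ketone carbon C4 on ring A. It is read as the C3=C4 double bond of a 4-silyloxy-2H-chromene and cut by ring-closing metathesis into a vinyl group on C2 and the silyl enol ether of a ring A acetyl group, so C4 arrives already at the ketone oxidation level.
3. The O1–C2 bond and the C2 stereocentre come from an iridium-catalysed, branched-selective asymmetric allylic etherification of the ring A acetophenone phenol with a ring B cinnamyl methyl carbonate.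
4. The carbonate is made from 3-hydroxy-4,5-dimethoxybenzaldehyde by benzylation, Horner–Wadsworth–Emmons olefination, reduction and acylation.
5. Rings A and B are bought; ring C is the only ring formed (step 7). Unmasking of the ketone and hydrogenolysis of the benzyl ether finish the route.

Key step: step 7

Assumption: the (Sa,Sc,Sc) antipode of the phosphoramidite ligand is taken to give the (S)-configured branched ether in step 5; if a check of the sense of induction on a small scale shows the reverse, the mirror-image ligand is used with no other change.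

**Route**

Step 1
Reactants: 1 3-hydroxy-4,5-dimethoxybenzaldehyde
Product: 2 3-(benzyloxy)-4,5-dimethoxybenzaldehyde
Conditions: BnBr, K2CO3, DMF, rt
Reagents that add atoms: benzyl bromide, BrCc1ccccc1
Why: Williamson ether synthesis, in which the carbonate-generated phenoxide displaces bromide from benzyl bromide while the aldehyde is untouched.

Step 2
Reactants: 2 3-(benzyloxy)-4,5-dimethoxybenzaldehyde; 3 triethyl phosphonoacetate
Product: 5 ethyl (2E)-3-[3-(benzyloxy)-4,5-dimethoxyphenyl]prop-2-enoate, via sodium phosphonate carbanion 4 (not isolated)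
Conditions: NaH, THF, 0 °C; then 2, 0 °C to rt
Reagents that add atoms: none
Why: Horner–Wadsworth–Emmons olefination, in which the stabilised phosphonate carbanion adds to the aldehyde and the oxaphosphetane collapses to the thermodynamically preferred E-cinnamate.

Step 3
Reactants: 5 ethyl (2E)-3-[3-(benzyloxy)-4,5-dimethoxyphenyl]prop-2-enoate
Product: 6 (2E)-3-[3-(benzyloxy)-4,5-dimethoxyphenyl]prop-2-en-1-ol
Conditions: i-Bu2AlH (2.5 equiv), CH2Cl2, −78 to 0 °C; aqueous potassium sodium tartrate (KNaC4H4O6) work-up
Reagents that add atoms: none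
Why: 1,2-reduction of the conjugated ester by the aluminium hydride through the aldehyde to the allylic alcohol, which should leave the C=C bond and the benzyl ether intact.

Step 4
Reactants: 6 (2E)-3-[3-(benzyloxy)-4,5-dimethoxyphenyl]prop-2-en-1-ol
Product: 7 (2E)-3-[3-(benzyloxy)-4,5-dimethoxyphenyl]prop-2-en-1-yl methyl carbonate
Conditions: ClCO2Me, pyridine, CH2Cl2, 0 °C
Reagents that add atoms: methyl chloroformate, COC(=O)Cl
Why: O-acylation of the primary allylic alcohol with a chloroformate, which installs the leaving group needed for the iridium step.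

Step 5
Reactants: 7 (2E)-3-[3-(benzyloxy)-4,5-dimethoxyphenyl]prop-2-en-1-yl methyl carbonate; 8 1-(2-hydroxy-3,4-dimethoxyphenyl)ethanone
Product: 10 1-{2-[(1S)-1-(3-benzyloxy-4,5-dimethoxyphenyl)prop-2-enyloxy]-3,4-dimethoxyphenyl}ethanone, via potassium 6-acetyl-2,3-dimethoxyphenolate 9 (not isolated)
Conditions: [Ir(cod)Cl]2 (2 mol %), (Sa,Sc,Sc)-N,N-bis(1-phenylethyl)dinaphtho[2,1-d:1',2'-f][1,3,2]dioxaphosphepin-4-amine (4 mol %), pre-activated with n-PrNH2 (THF, 50 °C, volatiles then removed); 8 (1.5 equiv), K3PO4 (1.0 equiv), THF, 25–50 °C, stopped at full conversion of 7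
Reagents that add atoms: none
Why: Iridium-catalysed asymmetric allylic etherification (Tsuji–Trost-type substitution), in which the cyclometallated iridium–phosphoramidite complex ionises the carbonate to an η3-allyl complex, phenoxide 9 attacks the aryl-bearing terminus anti to the metal to give the branched ether, the ligand antipode fixes the allyl face bound to iridium and hence the (S) configuration at the future C2, and the excess phenol buffers the released methoxide so that the methyl ketone is not enolised.

Step 6
Reactants: 10 1-{2-[(1S)-1-(3-benzyloxy-4,5-dimethoxyphenyl)prop-2-enyloxy]-3,4-dimethoxyphenyl}ethanone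
Product: 11 tert-butyl{[1-(2-{[(1S)-1-(3-benzyloxy-4,5-dimethoxyphenyl)prop-2-en-1-yl]oxy}-3,4-dimethoxyphenyl)ethenyl]oxy}dimethylsilane (the tert-butyldimethylsilyl enol ether of 10)
Conditions: TBSOTf (1.3 equiv), Et3N (2.5 equiv), CH2Cl2, −78 to 0 °C; aqueous NaHCO3 work-up, Et3N-deactivated silica
Reagents that add atoms: tert-butyldimethylsilyl trifluoromethanesulfonate, CC(C)(C)[Si](C)(C)OS(=O)(=O)C(F)(F)F
Why: Soft enolisation, in which the silyl triflate activates the ketone and triethylamine removes a proton from the only enolisable position (the methyl group) to give the single possible silyl enol ether, the excess amine and low temperature keeping the medium non-acidic so that the allylic, benzylic C–O bond should not ionise.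

Step 7
Reactants: 11 tert-butyl{[1-(2-{[(1S)-1-(3-benzyloxy-4,5-dimethoxyphenyl)prop-2-en-1-yl]oxy}-3,4-dimethoxyphenyl)ethenyl]oxy}dimethylsilane
Product: 12 (2S)-2-(3-benzyloxy-4,5-dimethoxyphenyl)-4-(tert-butyldimethylsilyloxy)-7,8-dimethoxy-2H-chromene
Conditions: second-generation Grubbs catalyst RuCl2(=CHPh)(H2IMes)(PCy3) (5–10 mol %), 1,4-benzoquinone (10 mol %), degassed CH2Cl2 (0.01 M), 40 °C, dark
Reagents that add atoms: none
Why: The ruthenium benzylidene should exchange onto the unhindered monosubstituted vinyl group to place an alkylidene on the future C3, which adds intramolecularly across the 1,1-disubstituted silyl enol ether to a ruthenacyclobutane whose cycloreversion forms C3=C4 and a ruthenium methylidene, with ethylene leaving as the driving force. The closest known reaction type is silyl enol ether–ene ring-closing metathesis to cyclic silyl enol ethers, including benzo-fused 4-silyloxy-1,2-dihydroquinolines from N-allyl 2-aminoacetophenone enol ethers, together with diene ring-closing metathesis of aryl allyl ethers to 2H-chromenes. Ring C is closed as a six-membered ring by this intramolecular [2+2]/retro-[2+2] sequence between two alkenes held ortho to each other on ring A, giving an endocyclic enol ether. No stereocentre is formed, and C2, set in step 5, is a spectator. The step needs the catalyst to load at the vinyl group and not at the electron-rich enol ether (where a Fischer-type carbene would form), which the steric shielding of the aryl- and silyloxy-substituted enol ether carbon should secure. It also needs the vinyl double bond not to migrate, which benzoquinone (a scavenger of ruthenium hydrides), moderate temperature and the neutral medium should secure, while high dilution disfavours dimerisation.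

Step 8
Reactants: 12 (2S)-2-(3-benzyloxy-4,5-dimethoxyphenyl)-4-(tert-butyldimethylsilyloxy)-7,8-dimethoxy-2H-chromene
Product: 13 (2S)-2-(3-benzyloxy-4,5-dimethoxyphenyl)-7,8-dimethoxy-2,3-dihydro-4H-chromen-4-one
Conditions: Bu4NF (1.1 equiv), AcOH (1.5 equiv), THF, −20 to 0 °C
Reagents that add atoms: none
Why: Fluoride-mediated cleavage of the silyl enol ether, in which fluoride attacks silicon and the liberated enolate is protonated at C3 by acetic acid before it can expel the O1 phenoxide (the retro-oxa-Michael path by which flavanones racemise), so C2 should be retained.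

Step 9
Reactants: 13 (2S)-2-(3-benzyloxy-4,5-dimethoxyphenyl)-7,8-dimethoxy-2,3-dihydro-4H-chromen-4-one
Product: 14 (2S)-2-(3-hydroxy-4,5-dimethoxyphenyl)-7,8-dimethoxy-2,3-dihydro-4H-chromen-4-one (target)
Conditions: H2 (1 atm), 10% Pd/C, EtOAc, rt, stopped after uptake of one equivalent
Reagents that add atoms: none
Why: Catalytic hydrogenolysis of the aryl benzyl ether, in which the unhindered primary benzylic C–O bond should cleave well before the hindered secondary C2–O1 bond or the aryl ketone is touched.

**Compound list**

1 | 3-hydroxy-4,5-dimethoxybenzaldehyde | O=Cc1cc(O)c(OC)c(OC)c1 | starting material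
2 | 3-(benzyloxy)-4,5-dimethoxybenzaldehyde | O=Cc1cc(OCc2ccccc2)c(OC)c(OC)c1 | intermediate
3 | triethyl phosphonoacetate | CCOC(=O)CP(=O)(OCC)OCC | starting material
4 | sodium salt of triethyl phosphonoacetate (sodium phosphonate carbanion) | CCOC(=O)[CH-]P(=O)(OCC)OCC.[Na+] | intermediate
5 | ethyl (2E)-3-[3-(benzyloxy)-4,5-dimethoxyphenyl]prop-2-enoate | CCOC(=O)/C=C/c1cc(OCc2ccccc2)c(OC)c(OC)c1 | intermediate
6 | (2E)-3-[3-(benzyloxy)-4,5-dimethoxyphenyl]prop-2-en-1-ol | OC/C=C/c1cc(OCc2ccccc2)c(OC)c(OC)c1 | intermediate
7 | (2E)-3-[3-(benzyloxy)-4,5-dimethoxyphenyl]prop-2-en-1-yl methyl carbonate | COC(=O)OC/C=C/c1cc(OCc2ccccc2)c(OC)c(OC)c1 | intermediate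
8 | 1-(2-hydroxy-3,4-dimethoxyphenyl)ethanone | CC(=O)c1ccc(OC)c(OC)c1O | starting material
9 | potassium 6-acetyl-2,3-dimethoxyphenolate | CC(=O)c1ccc(OC)c(OC)c1[O-].[K+] | intermediate
10 | 1-{2-[(1S)-1-(3-benzyloxy-4,5-dimethoxyphenyl)prop-2-enyloxy]-3,4-dimethoxyphenyl}ethanone | COc1cc([C@@H](Oc2c(C(C)=O)ccc(OC)c2OC)C=C)cc(OCc2ccccc2)c1OC | intermediate
11 | tert-butyl{[1-(2-{[(1S)-1-(3-benzyloxy-4,5-dimethoxyphenyl)prop-2-en-1-yl]oxy}-3,4-dimethoxyphenyl)ethenyl]oxy}dimethylsilane | COc1cc([C@@H](Oc2c(C(=C)O[Si](C)(C)C(C)(C)C)ccc(OC)c2OC)C=C)cc(OCc2ccccc2)c1OC | intermediate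
12 | (2S)-2-(3-benzyloxy-4,5-dimethoxyphenyl)-4-(tert-butyldimethylsilyloxy)-7,8-dimethoxy-2H-chromene | COc1cc([C@@H]2C=C(O[Si](C)(C)C(C)(C)C)c3ccc(OC)c(OC)c3O2)cc(OCc2ccccc2)c1OC | intermediate
13 | (2S)-2-(3-benzyloxy-4,5-dimethoxyphenyl)-7,8-dimethoxy-2,3-dihydro-4H-chromen-4-one | COc1cc([C@@H]2CC(=O)c3ccc(OC)c(OC)c3O2)cc(OCc2ccccc2)c1OC | intermediate
14 | (2S)-2-(3-hydroxy-4,5-dimethoxyphenyl)-7,8-dimethoxy-2,3-dihydro-4H-chromen-4-one | COc1cc([C@@H]2CC(=O)c3ccc(OC)c(OC)c3O2)cc(O)c1OC | target

**Step count and risk**

Total step count: 9. Longest linear sequence: 9 steps (1 to 14); the acetophenone 8 enters unchanged in step 5.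

Steps most likely to fail:

Step 7 (ring-closing metathesis). The catalyst may be trapped at the enol ether as an unreactive Fischer-type carbene, closure onto the hindered 1,1-disubstituted alkene may be slower than dimerisation through the vinyl groups, or ruthenium hydrides may move the vinyl double bond into conjugation and erase C2. The fallback closes ring C at O1–C2 instead of C3–C4; it sets out from 2 and returns at 13. Claisen–Schmidt condensation of 2 with 8 (KOH, EtOH, rt) should give the chalcone (2E)-3-[3-(benzyloxy)-4,5-dimethoxyphenyl]-1-(2-hydroxy-3,4-dimethoxyphenyl)prop-2-en-1-one F1. Oxa-Michael cyclisation (NaOAc, EtOH–H2O, reflux) should then give racemic 2-(3-benzyloxy-4,5-dimethoxyphenyl)-7,8-dimethoxy-2,3-dihydro-4H-chromen-4-one F2. Preparative chromatography on a cellulose tris(3,5-dimethylphenylcarbamate) chiral phase would separate 13 from (2R)-2-(3-benzyloxy-4,5-dimethoxyphenyl)-7,8-dimethoxy-2,3-dihydro-4H-chromen-4-one F3, which is re-equilibrated through F1 under the same acetate conditions and recycled.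

Step 5 (iridium-catalysed etherification). The phenoxide is flanked by a methoxy and an acetyl group and can chelate its counter-ion through the carbonyl, so attack on the allyl complex may be slow. This would allow formation of the linear ether and erosion of enantiopurity through reversible ionisation of the product. The fallback sets C2 with a small oxygen nucleophile and forms O1–C2 by inversion; it sets out from 7 and returns at 10. Iridium-catalysed substitution of 7 with KOSiEt3 under the same catalyst system, but with the mirror-image ligand, should give {[(1R)-1-(3-benzyloxy-4,5-dimethoxyphenyl)prop-2-en-1-yl]oxy}triethylsilane F4. Bu4NF in THF would release (1R)-1-(3-benzyloxy-4,5-dimethoxyphenyl)prop-2-en-1-ol F5. Mitsunobu etherification of F5 with 8 (PPh3, diisopropyl azodicarboxylate, toluene, 0 °C) should then give 10 with inversion.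

Step 9 (hydrogenolysis). Over-reduction may occur, by hydrogenolytic scission of the benzylic C2–O1 bond (opening ring C to a dihydrochalcone) or by reduction of the aryl ketone before debenzylation is complete. The fallback replaces reductive cleavage by Lewis-acid cleavage with a cation scavenger; it sets out from 13 and returns at 14 and makes no new compound (F0). The conditions are BCl3 (2 equiv) and pentamethylbenzene (3 equiv) in CH2Cl2 at −78 °C, quenched cold with methanol.

**Further compounds**

F1 | step 7 | (2E)-3-[3-(benzyloxy)-4,5-dimethoxyphenyl]-1-(2-hydroxy-3,4-dimethoxyphenyl)prop-2-en-1-one | COc1cc(/C=C/C(=O)c2ccc(OC)c(OC)c2O)cc(OCc2ccccc2)c1OC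
F2 | step 7 | racemic 2-(3-benzyloxy-4,5-dimethoxyphenyl)-7,8-dimethoxy-2,3-dihydro-4H-chromen-4-one | COc1cc(C2CC(=O)c3ccc(OC)c(OC)c3O2)cc(OCc2ccccc2)c1OC
F3 | step 7 | (2R)-2-(3-benzyloxy-4,5-dimethoxyphenyl)-7,8-dimethoxy-2,3-dihydro-4H-chromen-4-one | COc1cc([C@H]2CC(=O)c3ccc(OC)c(OC)c3O2)cc(OCc2ccccc2)c1OC
F4 | step 5 | {[(1R)-1-(3-benzyloxy-4,5-dimethoxyphenyl)prop-2-en-1-yl]oxy}triethylsilane | COc1cc([C@H](O[Si](CC)(CC)CC)C=C)cc(OCc2ccccc2)c1OC
F5 | step 5 | (1R)-1-(3-benzyloxy-4,5-dimethoxyphenyl)prop-2-en-1-ol | COc1cc([C@H](O)C=C)cc(OCc2ccccc2)c1OC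
F0 | step 9 | none | none
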